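Temperature is what separates autumn from midnight, which carry the same charges for 20 h: autumn spends 10 h at 5 °C before going to 45 °C, and midnight stands at 45 °C throughout.

the same everywhere: initiator 0.32 mM
- ash: substrate 0.065 M; reagent 0.044 M; scavenger 0.052 M; temperature 0 °C; run made earlier
- larch: substrate 0.065 M; reagent 0.098 M; scavenger 0.052 M; temperature 25 °C; run made earlier
- alder: substrate 0.13 M; reagent 0.065 M; scavenger 0.052 M; temperature 0 °C; run made earlier
- autumn: substrate 0.065 M; reagent 0.0650 M; scavenger 0.0520 M; at 5 °C until 10 h, from then on at 45 °C; time 20 h
- midnight: substrate 0.065 M; reagent 0.0650 M; scavenger 0.0520 M; at 45 °C throughout; time 20 h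

| run | time / h | product / % |
|---|---|---|
| ash | 1.00 | 34 |
| ash | 1.50 | 45 |
| ash | 2.50 | 54 |
| ash | 4.00 | 62 |
| ash | 8.00 | 66 |
| ash | 12.0 | 68 |
| larch | 0.333 | 86 |
| larch | 0.500 | 95 |
| larch | 1.00 | 99 |
| larch | 1.33 | 96 |
| larch | 3.00 | 99 |
| larch | 4.00 | 96 |
| alder | 1.00 | 26 |
| alder | 3.00 | 44 |
| alder | 6.00 | 49 |
| alder | 8.00 | 49 |
| alder | 12.0 | 52 |

(standard deviation of a reading: 1.5 percentage points)

- percent here means substrate units held: one ended chains B counts as two
- what is said of product includes crystals
- what is said of released group includes idle adduct
- crystals is a solid; its amount is given per volume of the solution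
- steps that have been proposed: 2 second chain carrier -> ended chains A; reagent + first chain carrier -> product + second chain carrier; substrate + second chain carrier -> released group + first chain carrier; substrate + released group <-> idle adduct; scavenger + released group -> scavenged by-product; substrate + initiating radical -> capped initiator + first chain carrier; initiator -> 2 initiating radical; 2 first chain carrier -> ended chains B; crystals <-> product

- which of the two ends with the higher amount of product, in percent of the substrate charged ("neither" if they lie within 2 percentage points) (autumn / midnight / neither)
- product at the end, in percent of the substrate charged, autumn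
- product at the end, in percent of the substrate charged, midnight

You can read the runs through one number. Since each unit of product takes one unit of reagent, the alder run at 3.00 h has a reach S, the natural logarithm of reagent charged over reagent left, of 2.12. At 1.00 h the ash run reads 0.698 and the alder run 0.734, although alder has twice the substrate and a different reagent charge. So I treat the reagent as falling pseudo-first-order, and I read a reach as a share of the reagent.

From above, the equal charges give both flasks a ceiling of 100%. From below, I take autumn's cold stage to reach at least as far as alder did at 0 °C, which gives 88.0%. I tighten this with the alder reading at 6.00 h, where 98.0% of the reagent stands as product, so I expect autumn near that figure.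

Midnight is harder: 45 °C lies above the warmest run, the larch run at 25 °C. The larch run at 0.500 h shows a reach of 0.995 at 25 °C, close under the 1.09 that its substrate charge allows, and that gives midnight 63.0%, but this floor holds on the condition that heating does not shorten the reach.

The forecast says 98% for autumn, 96% for midnight and neither for the comparison, both inside these brackets: “Larch shows no sign of stalling, so I expect it to finish too, though this is uncertain”.

Autumn ends at 97.6%, but midnight ends at 38.2%, below the conditional floor, so the higher flask is autumn.

    2 second chain carrier → ended chains A (k = 2.50 × 10⁷ /M/s, Ea = 18.0 kJ/mol)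
    reagent + first chain carrier → product + second chain carrier (k = 2.24 × 10⁵ /M/min, Ea = 11.0 kJ/mol)
    substrate + second chain carrier → released group + first chain carrier (k = 1.22 × 10⁵ /M/s, Ea = 27.0 kJ/mol)
    substrate + released group ⇌ idle adduct, settled at all times (K = 6.90 /M, ΔH = 4.00 kJ/mol)
    scavenger + released group → scavenged by-product (k = 1.67 /M/min, Ea = 49.0 kJ/mol)
    substrate + initiating radical → capped initiator + first chain carrier (k = 2.26 × 10⁵ /M/s, Ea = 12.0 kJ/mol)
    initiator → 2 initiating radical (k = 0.00997 /min, Ea = 82.0 kJ/mol)
    2 first chain carrier → ended chains B (k = 7.10 × 10⁶ /M/s, Ea = 17.0 kJ/mol)
    crystals ⇌ product, rate k9*(cs9 - [product]) while solid is left; crystals form when [product] > cs9 (solubility = 0.0550 M, k = 0.262 /min)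
    (constants at 5 °C)

Midnight keeps 62% of its reagent with 0% of its initiator left, a reach of 0.478, less than the 2.12 read from the alder run at 3.00 h. A neighbour of autumn charged with 0.039 M of reagent gets the same reckoning: a ceiling of 60.0% and, from alder's reach, a floor of 52.8%. That neighbour ends at 58.5%, with 2.4% of its reagent left, the share autumn keeps of its own, 2.4%.

(The earlier runs and the new flask come from a simulation from invented constants.)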